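The west run showed how fast the pool of the two substrates falls, and the south run how fast its excess dies; I used both clocks on Saturday's and Thursday's flasks.

| setting | south | west | Saturday's | Thursday's |
|---|---|---|---|---|
| left-handed substrate | 0.41 M | 0.41 M | 0.41 M | 0.41 M |
| right-handed substrate | 0.41 M | 0.41 M | 0.41 M | 0.41 M |
| partner | 1.3 equiv | 2 equiv | 2.00 equiv | 2.00 equiv |
| free catalyst | 2.5 mol% | 2.5 mol% | 2.5 mol% | 8 mol% |
| racemization catalyst | 2 mol% | 4 mol% | 2 mol% | 2 mol% |
| remark | run made earlier | run made earlier |  |  |
| time |  |  | 2.0 min | 2.0 min |

| run | time / s | right-handed substrate / % | left-handed substrate / % |
|---|---|---|---|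
| south | 10.0 | 44.8 | 39.3 |
| south | 20.0 | 39.9 | 34.2 |
| south | 30.0 | 36.7 | 29.8 |
| south | 40.0 | 33.6 | 27.3 |
| west | 10.0 | 42.1 | 35.7 |
| west | 20.0 | 35.3 | 27.8 |
| west | 30.0 | 30.3 | 21.6 |
| west | 40.0 | 27.4 | 19.0 |

(readings scatter by 0.5 percentage points)

- free catalyst is single-handed; left-handed substrate and right-handed substrate are mirror images of each other, charged as a racemate, each of them at the stated concentration
- an excess is the difference of the two amounts in percent of their sum
- an excess is below zero if the other one leads
- no earlier run changes the charge of free catalyst; that part of a forecast is a guess

1. the flask that ends with the higher excess of right-handed substrate over left-handed substrate among what is left of the two, or "neither" when 2 percentage points or less lies between them (Saturday's / Thursday's / neither)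
2. excess of right-handed substrate over left-handed substrate among what is left of the two at the end, Saturday's
3. excess of right-handed substrate over left-handed substrate among what is left of the two at the end, Thursday's

I read the west table first. At 2 equiv the partner matches the two substrates together, so I took a second-order fall of the pool. Its last row, 46.4% left at 40.0 s, gave a half-time of 34.6 s. That curve gives 63.4% at 20.0 s, and that row reads 63.1%. The first west row gave 0.328 of excess per unit of ln fall of the pool, a selectivity factor near 1.98.

Then I read the south table, which has the racemization catalyst loading of both new flasks. Its last row should have made 16.3% of excess but shows 10.3%. Its four rows average 8.74%. That loss gave the excess lifetime, the time in which racemization takes an excess down by a factor e: 59.2 s.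

My rule was that excess made earlier than one lifetime before the end is gone, while excess made inside that window stands. Scaling by loading, which is a guess, Thursday's half-time of 10.8 s is shorter than Saturday's. In the last lifetime the pool falls by a factor 1.62 in Saturday's and 1.83 in Thursday's. So I reckoned 15.8% for Saturday's and 19.7% for Thursday's, the higher.

The forecast differed from my reckoning: Saturday's, with 11% and 7%. For Thursday's its ground was “Racemization then catches up”.

    2 racemization catalyst ⇌ resting dimer, settled at all times (K = 91.0 /M)
    partner → decomposition product (k = 1.70 × 10⁻⁵ /s)
    left-handed substrate + racemization catalyst ⇌ right-handed substrate + racemization catalyst, rate k3*[racemization catalyst]*[left-handed substrate] forward; the back reaction follows from the equilibrium constant (k = 1.60 /M/s)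
    partner + free catalyst + right-handed substrate → free catalyst + right-handed product (k = 2.50 /M²/s)
    partner → decomposed reagent (k = 8.20 × 10⁻⁴ /s)
    partner + free catalyst + left-handed substrate → free catalyst + left-handed product (k = 4.80 /M²/s)

The simulation gave 17.6% for Saturday's and 25.2% for Thursday's, so Thursday's ended higher. By my reading of the excess lifetime, 59.2 s, the 2.0 min of Saturday's flask came to 2.03 such lifetimes. The neighbour is Saturday's flask read at 5.0 min. There my curve has the pool fall by a factor 1.21 in the last lifetime, and my rule turns that into 6.38%. That flask stood at 7.12%, with right-handed substrate at 6.85% and left-handed substrate at 5.94%.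

The numbers in the tables are simulated on assumed constants, and the scatter is random.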